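**Plan**

- Retrosynthesis: cut the coumarin O5–CH3 bond (back to a 5,7-diol, O7 masked as a benzyl ether), then C4–C4a and O1–C2 of the pyranone ring, giving phloroglucinol and a 2-aryl-3-oxopropanoate.
- The side arm is cut further at the formyl C–Cα bond, the aryl–CH2 bond (aryl shift from an acetyl group) and the chroman O–CH3 bond. The dihydropyran ring is cut at C4–C4a and O1–C2, back to 2,4-dihydroxyacetophenone and prenal.
- Forward: the dihydropyran ring of the chroman is built first (chromenylation, hydrogenation). The acetyl group is then taken to CH2CO2Me and CH(CHO)CO2Me. The pyranone ring is closed onto phloroglucinol in one operation. O7 benzylation, O5 methylation and debenzylation finish the route.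
- Enabling feature: the pyranone ring (O1, C2, C3, C4, C4a, C8a) carries its aryl group on C3 and hydrogen on C4, and is fused to a benzene ring oxygenated at C5, C7 and C8a. That is a phloroglucinol pattern, so the two ring-forming bonds map onto a threefold-symmetric triphenol and an α-formyl arylacetate.
- Stereochemistry: none has to be set, because the target has no stereocentre and no stereogenic double bond.

Key step: step 6

Remark: the target is achiral, so the structure as drawn is the only stereoisomer and "single enantiomer" is read as that structure.

**Route**

Step 1
Reactants: 1 (2,4-dihydroxyacetophenone) and 2 (3-methylbut-2-enal)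
Product: 4 chromene ketone 1-(5-hydroxy-2,2-dimethyl-2H-chromen-6-yl)ethan-1-one, via ortho-quinone methide dienone 3 (not isolated)
Conditions: pyridine, 140 °C (sealed vessel)
Reagents that add atoms: none
Why: Pyridine-promoted chromenylation, in which aldol-type (Knoevenagel) condensation of the aldehyde at C3 of 1 (the carbon flanked by both hydroxyls) gives dienone 3, which closes by oxa-6π electrocyclisation through the free 4-oxygen because the 2-hydroxyl is held in a hydrogen bond to the acetyl group.

Step 2
Reactants: 4 (chromene ketone)
Product: 5 chroman ketone 1-(5-hydroxy-2,2-dimethylchroman-6-yl)ethan-1-one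
Conditions: H2 (1 atm), 10% Pd/C, EtOAc, rt
Reagents that add atoms: none
Why: Catalytic hydrogenation of the styrene-type chromene double bond is fast at 1 atm whereas the hydrogen-bonded aryl ketone is reduced far more slowly, so stopping after one equivalent of hydrogen should give the chroman.

Step 3
Reactants: 5 (chroman ketone)
Product: 6 methyl ether 1-(5-methoxy-2,2-dimethylchroman-6-yl)ethan-1-one
Conditions: MeI, K2CO3, DMF, 50 °C
Reagents that add atoms: iodomethane, CI
Why: Williamson O-methylation of the phenol, where the chelated and doubly flanked hydroxyl calls for warm DMF and excess reagent, conditions that touch nothing else in 5.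

Step 4
Reactants: 6 (methyl ether ketone)
Product: 7 arylacetate methyl 2-(5-methoxy-2,2-dimethylchroman-6-yl)acetate
Conditions: Tl(NO3)3·3H2O, MeOH, HClO4 (cat.), rt
Reagents that add atoms: methanol, CO
Why: Thallium(III) nitrate oxidative rearrangement of an aryl methyl ketone (McKillop–Taylor), in which oxythallation of the enol form is followed by a 1,2-shift of the electron-rich aryl group with loss of thallium(I), turning the acetyl group into the methyl arylacetate.

Step 5
Reactants: 7 (arylacetate) and 8 (methyl formate)
Product: 9 formyl ester methyl 2-(5-methoxy-2,2-dimethylchroman-6-yl)-3-oxopropanoate (racemic, in equilibrium with its hydroxymethylene enol)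
Conditions: NaH, HCO2Me (excess), THF, 0 °C to rt; then aq. HCl
Reagents that add atoms: none
Why: Crossed Claisen condensation with non-enolisable methyl formate, driven by formation of the sodium enolate of the product, which is released on acidification and should be used without delay.

Step 6
Reactants: 9 (formyl ester) and 10 (phloroglucinol)
Product: 12 5,7-dihydroxy-3-(5-methoxy-2,2-dimethylchroman-6-yl)coumarin, via trihydroxyphenyl acrylate ester 11 (not isolated)
Conditions: 10 (1.1 equiv), HCl(g)-saturated AcOH, 0 °C to rt, then 50 °C
Reagents that add atoms: none
Why: Acid activates the formyl (hydroxymethylene) carbon of 9, a ring carbon of 10 attacks it in a Friedel–Crafts hydroxyalkylation that forms C4–C4a, and loss of water gives acrylate 11, whose double bond can isomerise under acid through its quinone-methide tautomer so that a phenol lies cis to the ester. That phenol then adds to the ester carbonyl and expels methanol, forming O1–C2 and closing the pyranone ring by 6-exo-trig lactonisation. The closest known reaction type is the Pechmann condensation of polyphenols with 2-aryl-3-oxopropanoates, an established entry to 3-arylcoumarins. No stereocentre is created, and the geometry of the transient alkene is lost once it is endocyclic. The step needs carbon attack at the formyl carbon instead of oxygen attack or ring acylation by the ester (the Simonis chromone outcome), one annulation only, and no choice of ring position: protic acid and the high carbon nucleophilicity of phloroglucinol favour the coumarin, the threefold symmetry of 10 makes its three ring carbons and three hydroxyls equivalent, and the conjugated lactone deactivates 12 towards a second annulation. The chroman ether and the aryl methyl ether of 9 should be inert to anhydrous HCl in acetic acid at this temperature, and the chroman ring is far less nucleophilic than 10, so it should not compete for the formyl group.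

Step 7
Reactants: 12 (5,7-dihydroxycoumarin)
Product: 13 7-benzyloxy-5-hydroxy-3-(5-methoxy-2,2-dimethylchroman-6-yl)coumarin
Conditions: BnBr (1.05 equiv), K2CO3 (1.1 equiv), acetone, rt
Reagents that add atoms: benzyl bromide, BrCc1ccccc1
Why: Williamson etherification with limiting base, in which the 7-hydroxyl should react first because its phenoxide is the better stabilised (para-quinoid conjugation through C4a–C4=C3 to the lactone carbonyl) and it is less hindered than the 5-hydroxyl peri to H-4.

Step 8
Reactants: 13 (7-benzyl ether)
Product: 14 7-benzyloxy-5-methoxy-3-(5-methoxy-2,2-dimethylchroman-6-yl)coumarin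
Conditions: MeI, K2CO3, acetone, reflux
Reagents that add atoms: iodomethane, CI
Why: Williamson O-methylation of the one remaining phenol, with the lactone, the benzyl ether and the chroman stable to anhydrous carbonate.

Step 9
Reactants: 14 (benzyl methyl diether)
Product: 15 7-hydroxy-5-methoxy-3-(5-methoxy-2,2-dimethylchroman-6-yl)coumarin (target)
Conditions: H2 (1 atm), 10% Pd/C, EtOAc–MeOH, rt
Reagents that add atoms: none
Why: Hydrogenolysis of the aryl benzyl ether over palladium, with the trisubstituted conjugated C3=C4 bond of the 3-arylcoumarin reduced much more slowly, so the reaction is stopped after one equivalent of hydrogen.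

**Compound list**

1 | 2,4-dihydroxyacetophenone | CC(=O)c1ccc(O)cc1O | starting material
2 | 3-methylbut-2-enal (prenal) | CC(C)=CC=O | starting material
3 | ortho-quinone methide dienone, 4-acetyl-3-hydroxy-2-(3-methylbut-2-enylidene)cyclohexa-3,5-dien-1-one (not isolated) | CC(=O)C1=C(O)C(=CC=C(C)C)C(=O)C=C1 | intermediate
4 | 1-(5-hydroxy-2,2-dimethyl-2H-chromen-6-yl)ethan-1-one | CC(=O)c1ccc2OC(C)(C)C=Cc2c1O | intermediate
5 | 1-(5-hydroxy-2,2-dimethylchroman-6-yl)ethan-1-one | CC(=O)c1ccc2OC(C)(C)CCc2c1O | intermediate
6 | 1-(5-methoxy-2,2-dimethylchroman-6-yl)ethan-1-one | CC(=O)c1ccc2OC(C)(C)CCc2c1OC | intermediate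
7 | methyl 2-(5-methoxy-2,2-dimethylchroman-6-yl)acetate | COC(=O)Cc1ccc2OC(C)(C)CCc2c1OC | intermediate
8 | methyl formate | COC=O | starting material
9 | methyl 2-(5-methoxy-2,2-dimethylchroman-6-yl)-3-oxopropanoate (racemic, enolisable) | COC(=O)C(C=O)c1ccc2OC(C)(C)CCc2c1OC | intermediate
10 | phloroglucinol (benzene-1,3,5-triol) | Oc1cc(O)cc(O)c1 | starting material
11 | methyl (Z)-2-(5-methoxy-2,2-dimethylchroman-6-yl)-3-(2,4,6-trihydroxyphenyl)acrylate (not isolated) | COC(=O)/C(=C\c1c(O)cc(O)cc1O)c1ccc2OC(C)(C)CCc2c1OC | intermediate
12 | 5,7-dihydroxy-3-(5-methoxy-2,2-dimethylchroman-6-yl)coumarin | COc1c(-c2cc3c(O)cc(O)cc3oc2=O)ccc2c1CCC(C)(C)O2 | intermediate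
13 | 7-benzyloxy-5-hydroxy-3-(5-methoxy-2,2-dimethylchroman-6-yl)coumarin | COc1c(-c2cc3c(O)cc(OCc4ccccc4)cc3oc2=O)ccc2c1CCC(C)(C)O2 | intermediate
14 | 7-benzyloxy-5-methoxy-3-(5-methoxy-2,2-dimethylchroman-6-yl)coumarin | COc1c(-c2cc3c(OC)cc(OCc4ccccc4)cc3oc2=O)ccc2c1CCC(C)(C)O2 | intermediate
15 | 7-hydroxy-5-methoxy-3-(5-methoxy-2,2-dimethylchroman-6-yl)coumarin | COc1c(-c2cc3c(OC)cc(O)cc3oc2=O)ccc2c1CCC(C)(C)O2 | target

**Step count**

Total: 9 steps. Longest linear sequence: 9 steps (1 to 15); compounds 2, 8 and 10 each enter in a single step.

**Steps most likely to fail**

Step 7. The two phenolic oxygens may be discriminated poorly, so that alkylation spreads over O5 and O7 or runs on to the bis-benzyl ether. The fallback sets out from 9 and brings the methyl ether in with the phenol partner. Under the conditions of step 6, 9 would be condensed with commercial 5-methoxyresorcinol (COc1cc(O)cc(O)c1) in place of phloroglucinol. Ring attack at either of the two equivalent carbons between a hydroxyl and the methoxyl, followed by lactonisation through the adjacent hydroxyl, would give the target directly. The regioisomeric coumarin from attack between the two hydroxyls would have to be removed by chromatography. This fallback comes back to the route at 15 and makes steps 7 to 9 unnecessary.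

Step 6. The formyl ester may lose its formyl group under acid (retro-Claisen), phloroglucinol may be consumed by repeated hydroxyalkylation to diarylmethane oligomers, or oxygen attack may divert material towards the chromone. The fallback sets out from 7 and forms the pyranone ring from a preformed aldehyde. Saponification (LiOH, THF–H2O, rt; then HCl) would give 2-(5-methoxy-2,2-dimethylchroman-6-yl)acetic acid F1. Perkin–Oglialoro condensation of this acid with commercial 2,4,6-trihydroxybenzaldehyde (Ac2O, Et3N, 110 °C) would build C3=C4 by aldol-type condensation and the lactone by acyl transfer, giving 5,7-diacetoxy-3-(5-methoxy-2,2-dimethylchroman-6-yl)coumarin F2. Acid methanolysis of the two aryl acetates (HCl, MeOH, 50 °C) would come back to the route at 12.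

Step 1. The condensation may stall at low conversion while prenal self-condenses to resin, and ring closure through the chelated oxygen or attack at C5 may erode the regiochemistry. The fallback sets out from 1 and uses a sigmatropic cascade instead of a condensation. Alkylation of the unchelated 4-hydroxyl with 3-chloro-3-methylbut-1-yne (K2CO3, KI, acetone, reflux) would give 1-[2-hydroxy-4-(2-methylbut-3-yn-2-yloxy)phenyl]ethan-1-one F3. Heating in N,N-diethylaniline at about 190 °C should trigger aromatic propargyl Claisen rearrangement to C3, a 1,5-hydrogen shift and oxa-6π electrocyclisation, coming back to the route at 4.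

**Further compounds**

F0 | step 7 | none | none
F1 | step 6 | 2-(5-methoxy-2,2-dimethylchroman-6-yl)acetic acid | OC(=O)Cc1ccc2OC(C)(C)CCc2c1OC
F2 | step 6 | 5,7-diacetoxy-3-(5-methoxy-2,2-dimethylchroman-6-yl)coumarin | COc1c(-c2cc3c(OC(C)=O)cc(OC(C)=O)cc3oc2=O)ccc2c1CCC(C)(C)O2
F3 | step 1 | 1-[2-hydroxy-4-(2-methylbut-3-yn-2-yloxy)phenyl]ethan-1-one | CC(=O)c1ccc(OC(C)(C)C#C)cc1O
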